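**Strategy.** Marchantin C is cut at the ArCH2–CH2Ar bridge that joins ring D (the 1,3-phenylene) to C4 of ring A (the 4-hydroxy-3-aryloxyphenyl ring). Both carbons of this bridge are benzylic, each bound to an arene, so each is carried as an aryl nitrile and unveiled as an aldehyde. An intramolecular McMurry coupling of the dialdehyde then forms this C–C bond and the 18-membered ring in one operation, with no need to differentiate the chain ends. The precursor is an open-chain bis(diaryl ether) bibenzyl dialdehyde, built from four commercial arenes by SNAr, Ullmann and B-alkyl Suzuki couplings; the ortho-linked, 2,3-dioxygenated ring C supplies the turn. Hydrogenation and O-demethylation finish the route.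

Key step: step 6

Remark on the chemistry: ring B is the 1,4-phenylene. The alkene of 13 is drawn Z, the geometry assumed for this ring; an E isomer would converge on 14 in step 7.

**Step 1**
Reactants: 1 3-hydroxybenzonitrile; 2 2-fluoro-3-methoxybenzaldehyde
Product: 3 3-(2-formyl-6-methoxyphenoxy)benzonitrile
Conditions: K2CO3, DMAc, 130 °C
Reagents that add atoms: none
Why: SNAr, in which the fluoride ortho to the formyl group is displaced by the phenoxide of 1 through a formyl-stabilised Meisenheimer adduct, giving the ring C–O–ring D ether.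

**Step 2**
Reactants: 3 3-(2-formyl-6-methoxyphenoxy)benzonitrile
Product: 4 3-(2-ethenyl-6-methoxyphenoxy)benzonitrile
Conditions: Ph3PCH3Br, KOtBu, THF, 0 °C to rt
Reagents that add atoms: methyltriphenylphosphonium bromide, C[P+](c1ccccc1)(c1ccccc1)c1ccccc1.[Br-]
Why: Wittig methylenation, in which the non-stabilised ylide attacks the aldehyde far faster than the aryl nitrile.

**Step 3**
Reactants: 5 3-hydroxy-4-methoxybenzonitrile; 6 1-bromo-4-iodobenzene
Product: 7 3-(4-bromophenoxy)-4-methoxybenzonitrile
Conditions: CuI (10 mol%), N,N-dimethylglycine·HCl (30 mol%), Cs2CO3, dioxane, 90 °C; 6 in 1.5-fold excess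
Reagents that add atoms: none
Why: Ullmann-type copper-catalysed O-arylation forming the ring A–O–ring B ether, in which C–I reacts much faster than C–Br, so the bromide is kept for step 4.

**Step 4**
Reactants: 4 3-(2-ethenyl-6-methoxyphenoxy)benzonitrile; 7 3-(4-bromophenoxy)-4-methoxybenzonitrile
Product: 9 3-(4-{2-[2-(3-cyanophenoxy)-3-methoxyphenyl]ethyl}phenoxy)-4-methoxybenzonitrile, via alkyl-9-BBN adduct 8 (not isolated)
Conditions: 9-BBN, THF, 0 °C to rt; then 7, Pd(dppf)Cl2 (5 mol%), aq. K3PO4, DMF, 60 °C
Reagents that add atoms: none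
Why: Anti-Markovnikov hydroboration of the styrene followed by B-alkyl Suzuki–Miyaura coupling with the aryl bromide should give the ring B–CH2CH2–ring C bridge directly, since 9-BBN reduces aryl nitriles only sluggishly at rt.

**Step 5**
Reactants: 9 3-(4-{2-[2-(3-cyanophenoxy)-3-methoxyphenyl]ethyl}phenoxy)-4-methoxybenzonitrile
Product: 11 3-(4-{2-[2-(3-formylphenoxy)-3-methoxyphenyl]ethyl}phenoxy)-4-methoxybenzaldehyde, via bis(aluminium aldimine) 10 (not isolated)
Conditions: DIBAL-H (2.4 equiv), CH2Cl2, −78 °C to −20 °C; then 1 M HCl, rt
Reagents that add atoms: water, O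
Why: DIBAL-H reduction of nitrile to aldehyde, in which hydride adds once to each C≡N and the N-aluminio aldimine resists further reduction at low temperature, then hydrolyses on acidic work-up.

**Step 6**
Reactants: 11 3-(4-{2-[2-(3-formylphenoxy)-3-methoxyphenyl]ethyl}phenoxy)-4-methoxybenzaldehyde
Product: 13 (Z)-dehydromarchantin C dimethyl ether (marchantin C dimethyl ether with a cis CH=CH in place of the ring D–ring A CH2CH2 bridge), via titanium pinacolate 12 (not isolated)
Conditions: TiCl4, Zn, pyridine, THF, reflux; 11 added by syringe pump over 24 h (final ca. 2 mM); aq. K2CO3 work-up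
Reagents that add atoms: none
Why: Low-valent titanium from TiCl4/Zn reduces both aryl aldehydes to titanium-bound ketyl radicals, which couple to the cyclic titanium pinacolate 12 and are deoxygenated at reflux to the alkene, so the C–C bond between the two former formyl carbons and the ring are made together. The closest known reaction type is the intramolecular McMurry coupling of aromatic dialdehydes to stilbene-bridged cyclophanes and macrocyclic bis(bibenzyl) ethers. One ring is closed, the 18-membered macrocycle, by end-to-end ketyl–ketyl coupling of the two chain termini. No stereocentre results, because the two carbinol centres of 12 are lost on deoxygenation and the alkene geometry is erased in step 7. The step needs intramolecular over intermolecular coupling, which slow addition of 11 to excess reagent (pseudo-high dilution) should secure, helped by the ortho ether/ethylene arms on ring C and the meta-linked rings A and D, which fold the chain; the aldehydes are the only reducible groups, so chemoselectivity is not at issue.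

**Step 7**
Reactants: 13 (Z)-dehydromarchantin C dimethyl ether
Product: 14 marchantin C dimethyl ether
Conditions: H2 (1 atm), 10% Pd/C, EtOAc, rt
Reagents that add atoms: none
Why: Heterogeneous catalytic hydrogenation should saturate the stilbene C=C to the CH2–CH2 bridge while aryl methyl and diaryl ethers stay untouched.

**Step 8**
Reactants: 14 marchantin C dimethyl ether
Product: 16 marchantin C, via bis(dibromoboryl) ether 15 (not isolated)
Conditions: BBr3, CH2Cl2, −78 °C to rt; then ice-water
Reagents that add atoms: none
Why: BBr3 demethylation of aryl methyl ethers, in which bromide attacks the methyl group of the boron-complexed ether, while the diaryl ethers offer no carbon open to SN2 attack and should survive.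

**Compound list**
1 | 3-hydroxybenzonitrile | N#Cc1cccc(O)c1 | starting material
2 | 2-fluoro-3-methoxybenzaldehyde | COc1cccc(C=O)c1F | starting material
3 | 3-(2-formyl-6-methoxyphenoxy)benzonitrile | COc1cccc(C=O)c1Oc1cccc(C#N)c1 | intermediate
4 | 3-(2-ethenyl-6-methoxyphenoxy)benzonitrile | COc1cccc(C=C)c1Oc1cccc(C#N)c1 | intermediate
5 | 3-hydroxy-4-methoxybenzonitrile | COc1ccc(C#N)cc1O | starting material
6 | 1-bromo-4-iodobenzene | Brc1ccc(I)cc1 | starting material
7 | 3-(4-bromophenoxy)-4-methoxybenzonitrile | COc1ccc(C#N)cc1Oc1ccc(Br)cc1 | intermediate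
8 | 3-{2-[2-(9-borabicyclo[3.3.1]nonan-9-yl)ethyl]-6-methoxyphenoxy}benzonitrile (alkyl-9-BBN adduct) | COc1cccc(CCB2C3CCCC2CCC3)c1Oc1cccc(C#N)c1 | intermediate (not isolated)
9 | 3-(4-{2-[2-(3-cyanophenoxy)-3-methoxyphenyl]ethyl}phenoxy)-4-methoxybenzonitrile | COc1ccc(C#N)cc1Oc1ccc(CCc2cccc(OC)c2Oc2cccc(C#N)c2)cc1 | intermediate
10 | bis(N-diisobutylaluminio aldimine) of 11 | COc1ccc(C=N[Al](CC(C)C)CC(C)C)cc1Oc1ccc(CCc2cccc(OC)c2Oc2cccc(C=N[Al](CC(C)C)CC(C)C)c2)cc1 | intermediate (not isolated)
11 | 3-(4-{2-[2-(3-formylphenoxy)-3-methoxyphenyl]ethyl}phenoxy)-4-methoxybenzaldehyde | COc1ccc(C=O)cc1Oc1ccc(CCc2cccc(OC)c2Oc2cccc(C=O)c2)cc1 | intermediate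
12 | macrocyclic titanium pinacolate, drawn as the dichlorotitanium(IV) 1,2-diolate (diastereomer mixture; both carbinol centres are lost in the same step) | COc1ccc2cc1Oc1ccc(cc1)CCc1cccc(OC)c1Oc1cccc(c1)C1O[Ti](Cl)(Cl)OC21 | intermediate (not isolated)
13 | (Z)-dehydromarchantin C dimethyl ether | COc1ccc(cc1O2)/C=C\c1cccc(c1)Oc1c(OC)cccc1CCc1ccc2cc1 | intermediate
14 | marchantin C dimethyl ether | COc1ccc2cc1Oc1ccc(cc1)CCc1cccc(OC)c1Oc1cccc(c1)CC2 | intermediate
15 | bis(O-dibromoboryl) derivative of marchantin C | BrB(Br)Oc1ccc2cc1Oc1ccc(cc1)CCc1cccc(OB(Br)Br)c1Oc1cccc(c1)CC2 | intermediate (not isolated)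
16 | marchantin C | Oc1ccc2cc1Oc1ccc(cc1)CCc1cccc(O)c1Oc1cccc(c1)CC2 | target

**Step count.** Total: 8 steps. Longest linear sequence: 7 steps (1, 2, 4, 5, 6, 7, 8); step 3 is a one-step branch.

**Steps most likely to fail**

1. Step 6 (key step). The two aldehydes may couple between molecules faster than within one and give oligomers, or the reaction may stall at the pinacol stage. The fallback sets out from dialdehyde 11. Reduction with NaBH4 (MeOH/THF, 0 °C) should give the bis(benzylic alcohol) F1, and PBr3 (CH2Cl2, 0 °C) should convert it into the bis(benzyl bromide) F2. An intramolecular Wurtz coupling of F2 (Na, catalytic tetraphenylethene, THF, slow addition at high dilution) should then close the same CH2–CH2 bond directly. The fallback comes back to the route at 14, so 13 and step 7 are not needed.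

2. Step 4. Hydroboration may be incomplete, the borane may begin to reduce a nitrile, or the alkylborane may undergo protodeboronation or β-hydride elimination instead of transmetalation. The fallback sets out from styrene 4 and bromide 7. A Mizoroki–Heck coupling (Pd(OAc)2, P(o-tol)3, Et3N, DMF, 100 °C) should give the (E)-stilbene dinitrile F3. Hydrogenation of F3 (H2 1 atm, Pd/C, EtOAc, rt, stopped once the alkene is consumed) should then return to the route at 9.

3. Step 1. Displacement of the fluoride, which is flanked by OMe and CHO, may be slow, and long heating with carbonate may degrade the aldehyde. The fallback sets out from phenol 1 and replaces the SNAr by a copper-catalysed Ullmann ether coupling with commercial 2-bromo-3-methoxybenzaldehyde in place of 2 (CuI, N,N-dimethylglycine·HCl, Cs2CO3, dioxane, 100 °C). This should give 3 directly, so the route is rejoined at 3 and no new compound arises (entry F0).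

**Further compounds**
F1 | step 6 | [3-(4-{2-[2-(3-(hydroxymethyl)phenoxy)-3-methoxyphenyl]ethyl}phenoxy)-4-methoxyphenyl]methanol (bis(benzylic alcohol)) | COc1ccc(CO)cc1Oc1ccc(CCc2cccc(OC)c2Oc2cccc(CO)c2)cc1
F2 | step 6 | 4-(bromomethyl)-2-(4-{2-[2-(3-(bromomethyl)phenoxy)-3-methoxyphenyl]ethyl}phenoxy)-1-methoxybenzene (bis(benzyl bromide)) | COc1ccc(CBr)cc1Oc1ccc(CCc2cccc(OC)c2Oc2cccc(CBr)c2)cc1
F3 | step 4 | 3-(4-{(E)-2-[2-(3-cyanophenoxy)-3-methoxyphenyl]ethenyl}phenoxy)-4-methoxybenzonitrile ((E)-stilbene dinitrile) | COc1ccc(C#N)cc1Oc1ccc(/C=C/c2cccc(OC)c2Oc2cccc(C#N)c2)cc1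
F0 | step 1 | none | none
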